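**Retrosynthetic overview**
1. Target ⇐ one-pot MOM removal and C–B oxidation of a macrocyclic (R)-benzylic pinacol boronate.
2. Key step, which closes the only new ring: Br–Li exchange on a seco aryl bromide, addition of the tethered aryllithium to the chain-end (S)-α-carbamoyloxy boronate to give a 23-membered borate, then 1,2-aryl shift from B to C with loss of carbamate. This contracts the ring to 22 members and forms the ring B–C bond and the (R) centre together.
3. Seco compound ⇐ Negishi coupling at the ring A iodide of a diaryl ether (ring A iodide, ring B bromide) with a C14 alkylzinc; diaryl ether ⇐ Chan–Lam coupling of a ring A boronic acid (from 3-iodophenol by Ir C–H borylation) with a ring B phenol (from resorcinol by ortho-lithiation/hydroxylation and para-bromination).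
4. C14 chain ⇐ B-alkyl Suzuki coupling of the (S)-α-carbamoyloxy boronate from hept-6-en-1-ol (sparteine lithiation–borylation) with the E vinyl iodide from 7-bromohept-1-yne (hydrozirconation–iodination).
5. Ring order: rings A and B are bought as benzenes; the macrocycle is the only ring made, in the penultimate step.

Assumption: the target SMILES is read as the (R)-carbinol with an E alkene in a 22-membered ring; 7-bromohept-1-yne and (−)-sparteine are taken as catalogue items.

**Route**

Step 1
Reactants: 1 3-iodophenol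
Product: 2 1-iodo-3-(methoxymethoxy)benzene
Conditions: MOMCl, i-Pr2NEt, CH2Cl2, 0 °C → rt
Reagents that add atoms: chloromethyl methyl ether (MOMCl), COCCl
Why: O-alkylation of the phenol with an α-chloro ether (Williamson-type) gives a MOM ether that survives the organolithium, boron and palladium steps to come.

Step 2
Reactants: 2 1-iodo-3-(methoxymethoxy)benzene
Product: 4 [3-iodo-5-(methoxymethoxy)phenyl]boronic acid, via pinacol boronate 3 (not isolated)
Conditions: B2pin2, [Ir(OMe)(cod)]2 (1.5 mol%), 4,4'-di-tert-butyl-2,2'-bipyridine, THF, 60 °C; then NaIO4, NH4OAc, acetone/H2O, rt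
Reagents that add atoms: bis(pinacolato)diboron (B2pin2), CC1(C)OB(OC1(C)C)B1OC(C)(C)C(C)(C)O1; water, O
Why: Sterically controlled Ir-catalysed C–H borylation (Hartwig–Miyaura) goes only to C5, the one C–H with no ortho substituent, and tolerates the C–I bond; periodate then cleaves the pinacol ester to the boronic acid.

Step 3
Reactants: 5 resorcinol (benzene-1,3-diol)
Product: 6 1,3-bis(methoxymethoxy)benzene
Conditions: MOMCl (2.4 equiv), i-Pr2NEt, CH2Cl2, 0 °C → rt
Reagents that add atoms: chloromethyl methyl ether (MOMCl), COCCl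
Why: Double O-alkylation protects both phenols and turns them into two cooperating ortho-directing groups for the next step.

Step 4
Reactants: 6 1,3-bis(methoxymethoxy)benzene
Product: 9 2,6-bis(methoxymethoxy)phenol, via aryllithium 7 (not isolated), via dimethyl arylboronate 8 (not isolated)
Conditions: n-BuLi, THF, 0 °C; B(OMe)3, −78 °C → rt; then AcOH, 30% H2O2, 0 °C → rt
Reagents that add atoms: hydrogen peroxide, OO
Why: Directed ortho-metalation between the two MOM ethers, borylation and peroxide oxidation of the C–B bond (aryl shift from boron to oxygen) place the third oxygen on C2.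

Step 5
Reactants: 9 2,6-bis(methoxymethoxy)phenol
Product: 10 4-bromo-2,6-bis(methoxymethoxy)phenol
Conditions: NBS, NaH (5 mol%), CHCl3, −45 °C → rt
Reagents that add atoms: N-bromosuccinimide (NBS), O=C1CCC(=O)N1Br
Why: Electrophilic aromatic bromination under phenoxide control goes para to the free OH, because both ortho positions are blocked and the phenoxide oxygen outweighs the two ether oxygens.

Step 6
Reactants: 4 [3-iodo-5-(methoxymethoxy)phenyl]boronic acid; 10 4-bromo-2,6-bis(methoxymethoxy)phenol
Product: 11 5-bromo-2-[3-iodo-5-(methoxymethoxy)phenoxy]-1,3-bis(methoxymethoxy)benzene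
Conditions: Cu(OAc)2 (1 equiv), pyridine, 4 Å MS, CH2Cl2, O2 (air), rt
Reagents that add atoms: none
Why: Chan–Lam oxidative C–O coupling runs at room temperature, accepts 2,6-disubstituted phenols and leaves the aryl iodide and aryl bromide untouched.

Step 7
Reactants: 12 hept-6-en-1-ol
Product: 13 hept-6-en-1-yl N,N-di(propan-2-yl)carbamate
Conditions: i-Pr2NC(O)Cl, Et3N, CH2Cl2, reflux
Reagents that add atoms: N,N-di(propan-2-yl)carbamoyl chloride, CC(C)N(C(C)C)C(Cl)=O
Why: O-Acylation gives the Hoppe carbamate, which first directs the asymmetric lithiation and later is the leaving group of the 1,2-shift.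

Step 8
Reactants: 13 hept-6-en-1-yl N,N-di(propan-2-yl)carbamate
Product: 16 (1S)-1-(4,4,5,5-tetramethyl-1,3,2-dioxaborolan-2-yl)hept-6-en-1-yl N,N-di(propan-2-yl)carbamate, via lithiated carbamate 14 (not isolated), via isopropoxy borate 15 (not isolated)
Conditions: s-BuLi, (−)-sparteine, Et2O, −78 °C, 5 h; i-PrOBpin, −78 °C → rt; then 1 M HCl
Reagents that add atoms: 2-isopropoxy-4,4,5,5-tetramethyl-1,3,2-dioxaborolane (i-PrOBpin), CC(C)OB1OC(C)(C)C(C)(C)O1
Why: Hoppe sparteine-mediated deprotonation removes the pro-S proton to give a configurationally stable (S)-α-lithio carbamate, and borylation with retention fixes the (S) centre that the key step later converts into the (R) centre of the target.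

Step 9
Reactants: 17 7-bromohept-1-yne
Product: 19 (1E)-7-bromo-1-iodohept-1-ene, via alkenyl-ZrCp2Cl 18 (not isolated)
Conditions: Cp2Zr(H)Cl, THF, rt; then I2, 0 °C
Reagents that add atoms: iodine, II
Why: Syn hydrozirconation puts zirconium on the terminal carbon and iodinolysis with retention gives only the E vinyl iodide, while the primary bromide is inert.

Step 10
Reactants: 16 (1S)-1-(4,4,5,5-tetramethyl-1,3,2-dioxaborolan-2-yl)hept-6-en-1-yl N,N-di(propan-2-yl)carbamate; 19 (1E)-7-bromo-1-iodohept-1-ene
Product: 21 (1S,8E)-14-bromo-1-(4,4,5,5-tetramethyl-1,3,2-dioxaborolan-2-yl)tetradec-8-en-1-yl N,N-di(propan-2-yl)carbamate, via alkyl-9-BBN 20 (not isolated)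
Conditions: 9-BBN-H, THF, 0 °C → rt; then 19, Pd(dppf)Cl2 (5 mol%), AsPh3, 3 M aq. K3PO4, DMF, rt
Reagents that add atoms: none
Why: Anti-Markovnikov hydroboration of the terminal alkene and B-alkyl Suzuki–Miyaura coupling with the vinyl iodide keep the E geometry; only the primary 9-BBN borane transmetalates, so the secondary pinacol boronate, its stereocentre and the alkyl bromide are spectators.

Step 11
Reactants: 21 (1S,8E)-14-bromo-1-(4,4,5,5-tetramethyl-1,3,2-dioxaborolan-2-yl)tetradec-8-en-1-yl N,N-di(propan-2-yl)carbamate; 11 5-bromo-2-[3-iodo-5-(methoxymethoxy)phenoxy]-1,3-bis(methoxymethoxy)benzene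
Product: 23 (1S,8E)-14-{3-[4-bromo-2,6-bis(methoxymethoxy)phenoxy]-5-(methoxymethoxy)phenyl}-1-(4,4,5,5-tetramethyl-1,3,2-dioxaborolan-2-yl)tetradec-8-en-1-yl N,N-di(propan-2-yl)carbamate, via alkylzinc bromide 22 (not isolated)
Conditions: Zn dust, LiCl, THF, 50 °C; then 11, Pd(dppf)Cl2 (5 mol%), THF, rt
Reagents that add atoms: none
Why: Zinc insertion into the primary C–Br bond gives an organozinc that does not attack boronic esters, and the Negishi coupling takes the ring A iodide and spares the electron-rich ring B bromide because oxidative addition to C–I is much faster.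

Step 12
Reactants: 23 (1S,8E)-14-{3-[4-bromo-2,6-bis(methoxymethoxy)phenoxy]-5-(methoxymethoxy)phenyl}-1-(4,4,5,5-tetramethyl-1,3,2-dioxaborolan-2-yl)tetradec-8-en-1-yl N,N-di(propan-2-yl)carbamate
Product: 26 tri-MOM macrocyclic (R)-benzylic pinacol boronate (22-membered ring; E alkene), via aryllithium 24 (not isolated), via macrocyclic lithium borate 25 (not isolated)
Conditions: t-BuLi (2.0 equiv), THF/Et2O, 1 mM, −100 → −78 °C; then MgBr2·OEt2, −78 → 40 °C; aq. NH4Cl
Reagents that add atoms: none
Why: Proposed new method: bromine–lithium exchange with t-BuLi at −100 °C is faster than addition of this bulky base to the hindered, carbonyl-chelated secondary boronic ester (the kinetic order behind in-situ-quench borylations and Parham cyclisations), so the tethered aryllithium 24 adds to boron and closes the 23-membered borate 25, and antiperiplanar 1,2-migration of the aryl group from boron to carbon with loss of the carbamate (promoted by MgBr2) contracts the ring by one atom to the 22-membered carbocycle, forms the ring B–C bond and inverts the (S) carbamate carbon to the (R) benzylic boronate; the closest known reaction type is the intermolecular Hoppe–Matteson/lithiation–borylation 1,2-metalate rearrangement of α-carbamoyloxy boronates with aryl metals, which has not been used to close a macrocycle by ring contraction.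

Step 13
Reactants: 26 tri-MOM macrocyclic (R)-benzylic pinacol boronate
Product: 28 target (R carbinol; E alkene), via triphenol boronate 27 (not isolated)
Conditions: HCl (2 M in MeOH), THF, 40 °C; then NaOH (aq), 30% H2O2, 0 °C → rt
Reagents that add atoms: hydrogen peroxide, OO
Why: Acetal exchange with methanol removes the three MOM ethers while the benzylic C–B bond cannot ionise as a free benzylic alcohol could, and hydroperoxide then oxidises the C–B bond with retention (carbon shift from boron to oxygen) to give the (R)-alcohol.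

**Compound list**
1 | 3-iodophenol | Oc1cccc(I)c1 | starting material
2 | 1-iodo-3-(methoxymethoxy)benzene | COCOc1cccc(I)c1 | intermediate
3 | 2-[3-iodo-5-(methoxymethoxy)phenyl]-4,4,5,5-tetramethyl-1,3,2-dioxaborolane (not isolated) | COCOc1cc(I)cc(c1)B1OC(C)(C)C(C)(C)O1 | intermediate
4 | [3-iodo-5-(methoxymethoxy)phenyl]boronic acid | COCOc1cc(I)cc(c1)B(O)O | intermediate
5 | resorcinol (benzene-1,3-diol) | Oc1cccc(O)c1 | starting material
6 | 1,3-bis(methoxymethoxy)benzene | COCOc1cccc(OCOC)c1 | intermediate
7 | [2,6-bis(methoxymethoxy)phenyl]lithium (not isolated) | [Li]c1c(OCOC)cccc1OCOC | intermediate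
8 | dimethyl [2,6-bis(methoxymethoxy)phenyl]boronate (not isolated) | COCOc1cccc(OCOC)c1B(OC)OC | intermediate
9 | 2,6-bis(methoxymethoxy)phenol | COCOc1cccc(OCOC)c1O | intermediate
10 | 4-bromo-2,6-bis(methoxymethoxy)phenol | COCOc1cc(Br)cc(OCOC)c1O | intermediate
11 | 5-bromo-2-[3-iodo-5-(methoxymethoxy)phenoxy]-1,3-bis(methoxymethoxy)benzene | COCOc1cc(I)cc(Oc2c(OCOC)cc(Br)cc2OCOC)c1 | intermediate
12 | hept-6-en-1-ol | C=CCCCCCO | starting material
13 | hept-6-en-1-yl N,N-di(propan-2-yl)carbamate | C=CCCCCCOC(=O)N(C(C)C)C(C)C | intermediate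
14 | (1S)-1-lithiohept-6-en-1-yl N,N-di(propan-2-yl)carbamate, as its (−)-sparteine complex (not isolated) | C=CCCCC[C@H]([Li])OC(=O)N(C(C)C)C(C)C | intermediate
15 | lithium isopropoxy(pinacolato)borate of the (1S)-1-(carbamoyloxy)hept-6-en-1-yl group (not isolated) | C=CCCCC[C@H]([B-]1(OC(C)C)OC(C)(C)C(C)(C)O1)OC(=O)N(C(C)C)C(C)C.[Li+] | intermediate
16 | (1S)-1-(4,4,5,5-tetramethyl-1,3,2-dioxaborolan-2-yl)hept-6-en-1-yl N,N-di(propan-2-yl)carbamate | C=CCCCC[C@H](B1OC(C)(C)C(C)(C)O1)OC(=O)N(C(C)C)C(C)C | intermediate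
17 | 7-bromohept-1-yne | C#CCCCCCBr | starting material
18 | [(1E)-7-bromohept-1-en-1-yl]ZrCp2Cl (not isolated) | BrCCCCC/C=C/[Zr](Cl)(C1C=CC=C1)C1C=CC=C1 | intermediate
19 | (1E)-7-bromo-1-iodohept-1-ene | BrCCCCC/C=C/I | intermediate
20 | (1S)-7-(9-borabicyclo[3.3.1]nonan-9-yl)-1-(4,4,5,5-tetramethyl-1,3,2-dioxaborolan-2-yl)heptyl N,N-di(propan-2-yl)carbamate (not isolated) | C(CCCCC[C@H](B3OC(C)(C)C(C)(C)O3)OC(=O)N(C(C)C)C(C)C)B1C2CCCC1CCC2 | intermediate
21 | (1S,8E)-14-bromo-1-(4,4,5,5-tetramethyl-1,3,2-dioxaborolan-2-yl)tetradec-8-en-1-yl N,N-di(propan-2-yl)carbamate | BrCCCCC/C=C/CCCCCC[C@H](B1OC(C)(C)C(C)(C)O1)OC(=O)N(C(C)C)C(C)C | intermediate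
22 | [(6E,14S)-14-(di(propan-2-yl)carbamoyloxy)-14-(4,4,5,5-tetramethyl-1,3,2-dioxaborolan-2-yl)tetradec-6-en-1-yl]zinc bromide (not isolated) | Br[Zn]CCCCC/C=C/CCCCCC[C@H](B1OC(C)(C)C(C)(C)O1)OC(=O)N(C(C)C)C(C)C | intermediate
23 | (1S,8E)-14-{3-[4-bromo-2,6-bis(methoxymethoxy)phenoxy]-5-(methoxymethoxy)phenyl}-1-(4,4,5,5-tetramethyl-1,3,2-dioxaborolan-2-yl)tetradec-8-en-1-yl N,N-di(propan-2-yl)carbamate | COCOc1cc(CCCCC/C=C/CCCCCC[C@H](B3OC(C)(C)C(C)(C)O3)OC(=O)N(C(C)C)C(C)C)cc(Oc2c(OCOC)cc(Br)cc2OCOC)c1 | intermediate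
24 | aryllithium of 23: lithium in place of the ring B bromine (not isolated) | COCOc1cc(CCCCC/C=C/CCCCCC[C@H](B3OC(C)(C)C(C)(C)O3)OC(=O)N(C(C)C)C(C)C)cc(Oc2c(OCOC)cc([Li])cc2OCOC)c1 | intermediate
25 | 23-membered macrocyclic lithium borate: pinacolato boron bonded to ring B C4 and to the (S) carbamate carbon (not isolated) | COCOc1cc2cc(c1)Oc1c(OCOC)cc(cc1OCOC)[B-]3(OC(C)(C)C(C)(C)O3)[C@H](OC(=O)N(C(C)C)C(C)C)CCCCCC/C=C/CCCCC2.[Li+] | intermediate
26 | tri-MOM macrocyclic boronate: target skeleton (22-membered ring, E alkene) with the three phenols as methoxymethyl ethers and the (R) benzylic carbon carrying 4,4,5,5-tetramethyl-1,3,2-dioxaborolan-2-yl in place of OH | COCOc1cc2cc(c1)Oc1c(OCOC)cc(cc1OCOC)[C@H](B3OC(C)(C)C(C)(C)O3)CCCCCC/C=C/CCCCC2 | intermediate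
27 | triphenol macrocyclic boronate: as 26 with three free phenols (not isolated) | Oc1cc2cc(c1)Oc1c(O)cc(cc1O)[C@H](B3OC(C)(C)C(C)(C)O3)CCCCCC/C=C/CCCCC2 | intermediate
28 | target, (R) benzylic alcohol, E alkene | Oc1cc2cc(c1)Oc1c(O)cc(cc1O)[C@H](O)CCCCCC/C=C/CCCCC2 | target

**Count and risks**
Total steps: 13. Longest linear sequence: 7 steps (resorcinol 5 → 6 → 9 → 10 → 11 → 23 → 26 → 28; steps 3, 4, 5, 6, 11, 12, 13).

Most likely to fail, step 12 (the proposed new ring-contracting macrocyclisation). The risks are attack of t-BuLi on boron before the exchange and intermolecular borate formation giving oligomers. The fallback uses only known chemistry, sets out from 10 and 21 (with 3 isolated in step 2 instead of being cleaved) and comes back at 26. Phenol 10 is silylated (TBSCl, imidazole, DMF) to tert-butyl[4-bromo-2,6-bis(methoxymethoxy)phenoxy]dimethylsilane F1. Bromine–lithium exchange (t-BuLi, THF, −78 °C) gives [4-(tert-butyldimethylsilyloxy)-3,5-bis(methoxymethoxy)phenyl]lithium F2, which is added at −78 °C to boronate 21 to give the open-chain lithium borate F3. MgBr2·OEt2 and warming bring about the same stereospecific 1,2-aryl shift, now intermolecular (Hoppe–Matteson homologation of an α-carbamoyloxy boronate with an aryl metal), and give the (R)-benzylic pinacol boronate bromide F4. Zinc insertion (Zn, LiCl, THF, 50 °C) gives the alkylzinc bromide F5, and Negishi coupling with iodide 3 (Pd(dppf)Cl2, rt) gives the bis-boronate silyl ether F6. K2CO3 in MeOH frees the phenol F7, and an intramolecular Chan–Lam coupling at 2 mM (Cu(OAc)2, pyridine, 4 Å MS, O2, CH2Cl2) closes the diaryl ether to 26.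

Second, step 11 (organozinc formation and iodide-selective Negishi coupling on a substrate with two boronic esters). The risks are sluggish zinc insertion and some coupling at the ring B bromide. The fallback sets out from 21 and 11 and comes back at 23: a nickel-catalysed reductive cross-electrophile coupling of the two halides in one flask (NiI2 10 mol%, 4,4'-di-tert-butyl-2,2'-bipyridine, Zn dust, NaI, DMPU, 60 °C). No organozinc reagent is prepared, the alkyl partner enters as a radical, and no new compound is made (entry F0).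

Third, step 13 (one-pot acid deprotection and oxidation). The risks are loss of the benzylic boronate in acid and over-oxidation of the free polyphenol in basic peroxide. The fallback sets out from 26 and comes back at 28 with the order reversed. The C–B bond is oxidised first (NaBO3·4H2O, THF/H2O, rt) to the tri-MOM macrocyclic (R)-alcohol F8, which is isolated. The three MOM ethers are then removed under heterogeneous, non-solvolytic conditions (NaHSO4·SiO2, CH2Cl2, rt) that do not ionise the benzylic alcohol.

Further compounds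
F1 | step 12 | tert-butyl[4-bromo-2,6-bis(methoxymethoxy)phenoxy]dimethylsilane | COCOc1cc(Br)cc(OCOC)c1O[Si](C)(C)C(C)(C)C
F2 | step 12 | [4-(tert-butyldimethylsilyloxy)-3,5-bis(methoxymethoxy)phenyl]lithium | COCOc1cc([Li])cc(OCOC)c1O[Si](C)(C)C(C)(C)C
F3 | step 12 | open-chain lithium borate from F2 and 21, (S) at the carbamate carbon | BrCCCCC/C=C/CCCCCC[C@H]([B-]1(OC(C)(C)C(C)(C)O1)c2cc(OCOC)c(O[Si](C)(C)C(C)(C)C)c(OCOC)c2)OC(=O)N(C(C)C)C(C)C.[Li+]
F4 | step 12 | 2-[(1R,8E)-14-bromo-1-[4-(tert-butyldimethylsilyloxy)-3,5-bis(methoxymethoxy)phenyl]tetradec-8-en-1-yl]-4,4,5,5-tetramethyl-1,3,2-dioxaborolane | BrCCCCC/C=C/CCCCCC[C@@H](B1OC(C)(C)C(C)(C)O1)c1cc(OCOC)c(O[Si](C)(C)C(C)(C)C)c(OCOC)c1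
F5 | step 12 | alkylzinc bromide from F4 (ZnBr in place of the bromine) | Br[Zn]CCCCC/C=C/CCCCCC[C@@H](B1OC(C)(C)C(C)(C)O1)c1cc(OCOC)c(O[Si](C)(C)C(C)(C)C)c(OCOC)c1
F6 | step 12 | bis-boronate silyl ether: ring A 3-(methoxymethoxy)-5-(pinacolboryl)phenyl joined through the (8E)-C14 chain to the (R)-benzylic pinacol boronate on ring B (OTBS, two OMOM) | COCOc1cc(CCCCC/C=C/CCCCCC[C@@H](B3OC(C)(C)C(C)(C)O3)c2cc(OCOC)c(O[Si](C)(C)C(C)(C)C)c(OCOC)c2)cc(c1)B4OC(C)(C)C(C)(C)O4
F7 | step 12 | phenol from F6 (free OH on ring B between the two MOM ethers) | COCOc1cc(CCCCC/C=C/CCCCCC[C@@H](B3OC(C)(C)C(C)(C)O3)c2cc(OCOC)c(O)c(OCOC)c2)cc(c1)B4OC(C)(C)C(C)(C)O4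
F0 | step 11 | none | none
F8 | step 13 | tri-MOM macrocyclic (R)-benzylic alcohol | COCOc1cc2cc(c1)Oc1c(OCOC)cc(cc1OCOC)[C@H](O)CCCCCC/C=C/CCCCC2
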